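Ring C is cut into two three-atom halves: O1–C2–C3, delivered by an enantiopure chlorohydrin, and C4–C4a–C8a, an ortho-fluorobenzonitrile whose nitrile carbon becomes C4 and whose C–F carbon becomes C8a. In one flask the chlorohydrin is converted into a β-oxido alkyllithium that adds to the nitrile (C3–C4); the tethered alkoxide then displaces fluoride (O1–C8a), and hydrolysis of the cyclic ketimine gives the chromanone with C2 untouched. The step exploits the 1,3-relationship of O1 and C3 about C2 in ring C and the ortho relationship of C4 and O1 on ring A. The precursor pair is a chlorohydrin and a fully substituted 2-fluorobenzonitrile that already carries the (R)-lavandulyl group.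

Key step: step 12

Remark: the side-chain centre is (R) only because CH2Ar outranks the prenyl CH2; in space it matches (S)-lavandulol, so the side chain is built by auxiliary-controlled alkylation, and 1-(2,4-dihydroxy-5-methoxyphenyl)ethan-1-one and 2,6-difluoro-4-methoxybenzonitrile are taken as catalogue compounds.

Step 1
Reactants: 1 (4S)-4-benzyl-1,3-oxazolidin-2-one; 2 3-methylbut-2-enoyl chloride
Product: 4 (4S)-4-benzyl-3-(3-methylbut-2-enoyl)-1,3-oxazolidin-2-one, via N-lithio oxazolidinone 3 (not isolated)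
Conditions: n-BuLi, THF, −78 °C; then 2, −78 → 0 °C
Reagents that add atoms: none
Why: N-acylation of the lithiated Evans auxiliary by the acid chloride, run cold so that neither conjugate addition nor deconjugation of the enoyl group competes.

Step 2
Reactants: 4 (4S)-4-benzyl-3-(3-methylbut-2-enoyl)-1,3-oxazolidin-2-one; 5 1-bromo-3-methylbut-2-ene (prenyl bromide)
Product: 7 (4S)-4-benzyl-3-[(2S)-5-methyl-2-(prop-1-en-2-yl)hex-4-enoyl]-1,3-oxazolidin-2-one, via sodium dienolate 6 (not isolated)
Conditions: NaN(SiMe3)2, THF, −78 °C; then 5, −78 → −40 °C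
Reagents that add atoms: none
Why: Evans-type deconjugative α-alkylation, in which γ-deprotonation gives the chelated (Z)-dienolate that is prenylated at Cα on the face opposite the benzyl group, which sets the (2S) centre.

Step 3
Reactants: 7 (4S)-4-benzyl-3-[(2S)-5-methyl-2-(prop-1-en-2-yl)hex-4-enoyl]-1,3-oxazolidin-2-one
Product: 8 (2S)-5-methyl-2-(prop-1-en-2-yl)hex-4-en-1-ol ((S)-lavandulol)
Conditions: LiBH4, H2O (1.1 equiv), Et2O, 0 °C
Reagents that add atoms: none
Why: Reductive cleavage of the imide by hydride attack at the exocyclic carbonyl should release the primary alcohol and the auxiliary without enolising the α-centre or touching the isolated alkenes.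

Step 4
Reactants: 8 (2S)-5-methyl-2-(prop-1-en-2-yl)hex-4-en-1-ol
Product: 9 (3S)-3-(iodomethyl)-2,6-dimethylhepta-1,5-diene ((S)-lavandulyl iodide)
Conditions: I2, PPh3, imidazole, CH2Cl2, 0 → 23 °C
Reagents that add atoms: iodine, II
Why: Appel iodination proceeds by SN2 displacement at the primary carbon, so the adjacent stereocentre is not involved.

Step 5
Reactants: 10 2,6-difluoro-4-methoxybenzonitrile
Product: 11 2-fluoro-6-hydroxy-4-methoxybenzonitrile
Conditions: KOH (2.5 equiv), DMSO–H2O (9:1), 60 °C; then aq. HCl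
Reagents that add atoms: potassium hydroxide, [K+].[OH-]
Why: Nucleophilic aromatic substitution (SNAr) of one of two equivalent fluorines ortho to the nitrile, after which the phenoxide formed deactivates the ring against a second substitution and the di-ortho-substituted nitrile resists hydrolysis.

Step 6
Reactants: 11 2-fluoro-6-hydroxy-4-methoxybenzonitrile
Product: 12 2-fluoro-4-methoxy-6-(methoxymethoxy)benzonitrile
Conditions: MOMCl, iPr2NEt, CH2Cl2, 0 → 23 °C
Reagents that add atoms: chloromethyl methyl ether, COCCl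
Why: Williamson-type O-alkylation of the acidic cyanophenol gives the MOM ether that later frees the 5-OH.

Step 7
Reactants: 12 2-fluoro-4-methoxy-6-(methoxymethoxy)benzonitrile
Product: 14 2-fluoro-3-iodo-4-methoxy-6-(methoxymethoxy)benzonitrile, via aryllithium 13 (not isolated)
Conditions: LiN(iPr)2, THF, −78 °C; then I2, −78 °C
Reagents that add atoms: iodine, II
Why: Directed ortho-metalation with an amide base should take the most acidic ring hydrogen, the one between F and OMe (fluorine acidifies its ortho position more than an alkoxy group does), the aryllithium being stable to LiF loss at −78 °C and the hindered nitrile inert to the bulky amide, before iodine traps it.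

Step 8
Reactants: 9 (3S)-3-(iodomethyl)-2,6-dimethylhepta-1,5-diene; 14 2-fluoro-3-iodo-4-methoxy-6-(methoxymethoxy)benzonitrile
Product: 16 2-fluoro-4-methoxy-6-(methoxymethoxy)-3-[(2R)-5-methyl-2-(prop-1-en-2-yl)hex-4-en-1-yl]benzonitrile, via lavandulylzinc iodide 15 (not isolated)
Conditions: 9, Zn dust, LiCl, THF, 40 °C; then 14, Pd(OAc)2 (2 mol %), SPhos (4 mol %), THF, 23 → 50 °C
Reagents that add atoms: none
Why: Negishi sp3–sp2 coupling, in which zinc insertion into the primary iodide leaves the β-stereocentre untouched and Pd(OAc)2/SPhos couples primary alkylzinc halides with di-ortho-substituted aryl iodides faster than β-hydride elimination, with nitrile and MOM ether inert to the organozinc.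

Step 9
Reactants: 17 1-(2,4-dihydroxy-5-methoxyphenyl)ethan-1-one
Product: 18 1-[5-methoxy-2,4-bis(methoxymethoxy)phenyl]ethan-1-one
Conditions: NaH (2.4 equiv), MOMCl (2.4 equiv), DMF, 0 → 23 °C
Reagents that add atoms: chloromethyl methyl ether, COCCl
Why: Williamson-type O-alkylation of both phenoxides, NaH being used so that the hydrogen-bonded 2-OH is also converted.

Step 10
Reactants: 18 1-[5-methoxy-2,4-bis(methoxymethoxy)phenyl]ethan-1-one
Product: 20 2-chloro-1-[5-methoxy-2,4-bis(methoxymethoxy)phenyl]ethan-1-one, via silyl enol ether 19 (not isolated)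
Conditions: LiN(SiMe3)2, Me3SiCl, THF, −78 → 0 °C; then NCS, 0 °C
Reagents that add atoms: N-chlorosuccinimide, O=C1CCC(=O)N1Cl
Why: α-Chlorination through the silyl enol ether keeps the medium free of acid (MOM ethers), avoids chlorination of the electron-rich ring and should stop at the monochloride.

Step 11
Reactants: 20 2-chloro-1-[5-methoxy-2,4-bis(methoxymethoxy)phenyl]ethan-1-one
Product: 21 (1R)-2-chloro-1-[5-methoxy-2,4-bis(methoxymethoxy)phenyl]ethan-1-ol
Conditions: RuCl[(S,S)-TsDPEN](p-cymene) (1 mol %), HCO2H–Et3N (5:2), EtOAc, 25 °C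
Reagents that add atoms: none
Why: Noyori–Ikariya asymmetric transfer hydrogenation, in which the (S,S)-catalyst delivers hydride to the carbonyl face that gives (S)-1-arylethanols from aryl methyl ketones, which for the chloromethyl ketone is the (R)-chlorohydrin because CH2Cl outranks aryl, with the C–Cl bond untouched.

Step 12
Reactants: 21 (1R)-2-chloro-1-[5-methoxy-2,4-bis(methoxymethoxy)phenyl]ethan-1-ol; 16 2-fluoro-4-methoxy-6-(methoxymethoxy)-3-[(2R)-5-methyl-2-(prop-1-en-2-yl)hex-4-en-1-yl]benzonitrile
Product: 25 (2S)-7-methoxy-2-[5-methoxy-2,4-bis(methoxymethoxy)phenyl]-5-(methoxymethoxy)-8-[(2R)-5-methyl-2-(prop-1-en-2-yl)hex-4-en-1-yl]-2,3-dihydro-4H-chromen-4-one, via β-oxido alkyllithium 22 (not isolated), via open-chain ketimine 23 (not isolated), via cyclic ketimine 24 (not isolated)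
Conditions: n-BuLi (1.0 equiv), THF, −78 °C; LiC10H8 (lithium naphthalenide, 2.0 equiv), −78 °C; then 16, −78 °C; then i-PrOH (1.1 equiv), DMF, −78 → 60 °C; then 0.5 M aq. HCl, THF, 0 °C
Reagents that add atoms: water, O
Why: Proposed new method: n-BuLi and then LiC10H8 turn 21 into the β-oxido alkyllithium 22 (a known Barluenga–Yus-type reagent, held at −78 °C, where the O–Li group is too poor a leaving group for β-elimination), and its carbanion adds to the linear, sterically undemanding nitrile of 16 to forge C3–C4; i-PrOH then protonates the more basic ketimide nitrogen, so that 23 holds a C=NH acceptor ortho to fluorine and a lithium alkoxide that displaces fluoride to form O1–C8a, and dilute acid hydrolyses the cyclic ketimine 24 to the ketone. The closest known reaction types are organolithium addition to 2-fluorobenzonitriles and the one-flask SNAr/Thorpe annulation of 2-fluorobenzonitriles with α-hydroxy esters to 3-aminobenzofurans, which joins the same two kinds of bond (aryl C–O and nitrile C–C); the sequence proposed here runs in the reverse order, with an unstabilised carbanion, and gives a six-membered ring, which has not been shown. Ring C closes by intramolecular nucleophilic aromatic substitution (addition–elimination at C8a through a Meisenheimer complex stabilised by the ortho C=NH group, six-membered, exo with respect to the C8–C8a bond), with LiF as the sink. C2 is not a new stereocentre: it is carried over from 21 unchanged because neither its C–O nor its C–H bond is touched, and the lavandulyl centre is remote. The step needs C- over O-attack on the nitrile (the carbanion is far more nucleophilic than the alkoxide), 1,2-addition to C≡N over attack of the alkyllithium at C–F or ortho-lithiation (fast at −78 °C), fluoride over OMOM as leaving group, and ring closure without loss of C2; the last is secured by closing at the imine level, where C3–H is hardly acidic so that retro-aldol-type cleavage, E1cB dehydration and ring-opening are held back, while the flanking lavandulyl group shields C8a–F from intermolecular attack by alkoxide bases.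

Step 13
Reactants: 25 (2S)-7-methoxy-2-[5-methoxy-2,4-bis(methoxymethoxy)phenyl]-5-(methoxymethoxy)-8-[(2R)-5-methyl-2-(prop-1-en-2-yl)hex-4-en-1-yl]-2,3-dihydro-4H-chromen-4-one
Product: 26 (2S)-2-(2,4-dihydroxy-5-methoxyphenyl)-5-hydroxy-7-methoxy-8-[(2R)-5-methyl-2-(prop-1-en-2-yl)hex-4-en-1-yl]-2,3-dihydro-4H-chromen-4-one (CNP0104733.2)
Conditions: 3 M aq. HCl, MeOH, 40 °C
Reagents that add atoms: none
Why: Acid-catalysed acetal exchange of the three aryl MOM ethers with methanol should free the phenols (the peri 5-O-MOM first), while aryl methyl ethers and the C2 centre are expected to survive dilute methanolic acid at this temperature.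

Compound list
1 | (4S)-4-benzyl-1,3-oxazolidin-2-one | O=C1OC[C@H](Cc2ccccc2)N1 | starting material
2 | 3-methylbut-2-enoyl chloride | CC(C)=CC(=O)Cl | starting material
3 | (4S)-4-benzyl-3-lithio-1,3-oxazolidin-2-one | [Li]N1C(=O)OC[C@@H]1Cc1ccccc1 | intermediate
4 | (4S)-4-benzyl-3-(3-methylbut-2-enoyl)-1,3-oxazolidin-2-one | CC(C)=CC(=O)N1C(=O)OC[C@@H]1Cc1ccccc1 | intermediate
5 | 1-bromo-3-methylbut-2-ene | CC(C)=CCBr | starting material
6 | sodium (1Z)-1-[(4S)-4-benzyl-2-oxo-1,3-oxazolidin-3-yl]-3-methylbuta-1,3-dien-1-olate | C=C(C)/C=C(\O[Na])N1C(=O)OC[C@@H]1Cc1ccccc1 | intermediate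
7 | (4S)-4-benzyl-3-[(2S)-5-methyl-2-(prop-1-en-2-yl)hex-4-enoyl]-1,3-oxazolidin-2-one | C=C(C)[C@H](CC=C(C)C)C(=O)N1C(=O)OC[C@@H]1Cc1ccccc1 | intermediate
8 | (2S)-5-methyl-2-(prop-1-en-2-yl)hex-4-en-1-ol | C=C(C)[C@H](CC=C(C)C)CO | intermediate
9 | (3S)-3-(iodomethyl)-2,6-dimethylhepta-1,5-diene | C=C(C)[C@H](CC=C(C)C)CI | intermediate
10 | 2,6-difluoro-4-methoxybenzonitrile | N#Cc1c(F)cc(OC)cc1F | starting material
11 | 2-fluoro-6-hydroxy-4-methoxybenzonitrile | N#Cc1c(O)cc(OC)cc1F | intermediate
12 | 2-fluoro-4-methoxy-6-(methoxymethoxy)benzonitrile | N#Cc1c(OCOC)cc(OC)cc1F | intermediate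
13 | [3-cyano-2-fluoro-6-methoxy-4-(methoxymethoxy)phenyl]lithium | N#Cc1c(OCOC)cc(OC)c([Li])c1F | intermediate
14 | 2-fluoro-3-iodo-4-methoxy-6-(methoxymethoxy)benzonitrile | N#Cc1c(OCOC)cc(OC)c(I)c1F | intermediate
15 | [(2S)-5-methyl-2-(prop-1-en-2-yl)hex-4-en-1-yl]zinc iodide | C=C(C)[C@H](CC=C(C)C)C[Zn]I | intermediate
16 | 2-fluoro-4-methoxy-6-(methoxymethoxy)-3-[(2R)-5-methyl-2-(prop-1-en-2-yl)hex-4-en-1-yl]benzonitrile | C=C(C)[C@H](CC=C(C)C)Cc1c(OC)cc(OCOC)c(C#N)c1F | intermediate
17 | 1-(2,4-dihydroxy-5-methoxyphenyl)ethan-1-one | CC(=O)c1cc(OC)c(O)cc1O | starting material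
18 | 1-[5-methoxy-2,4-bis(methoxymethoxy)phenyl]ethan-1-one | CC(=O)c1cc(OC)c(OCOC)cc1OCOC | intermediate
19 | ({1-[5-methoxy-2,4-bis(methoxymethoxy)phenyl]ethenyl}oxy)trimethylsilane | C=C(O[Si](C)(C)C)c1cc(OC)c(OCOC)cc1OCOC | intermediate
20 | 2-chloro-1-[5-methoxy-2,4-bis(methoxymethoxy)phenyl]ethan-1-one | O=C(CCl)c1cc(OC)c(OCOC)cc1OCOC | intermediate
21 | (1R)-2-chloro-1-[5-methoxy-2,4-bis(methoxymethoxy)phenyl]ethan-1-ol | O[C@H](c1cc(OC)c(OCOC)cc1OCOC)CCl | intermediate
22 | lithium (1S)-2-lithio-1-[5-methoxy-2,4-bis(methoxymethoxy)phenyl]ethan-1-olate | [Li]O[C@H](c1cc(OC)c(OCOC)cc1OCOC)C[Li] | intermediate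
23 | lithium (1S)-3-{2-fluoro-4-methoxy-6-(methoxymethoxy)-3-[(2R)-5-methyl-2-(prop-1-en-2-yl)hex-4-en-1-yl]phenyl}-3-imino-1-[5-methoxy-2,4-bis(methoxymethoxy)phenyl]propan-1-olate | C=C(C)[C@H](CC=C(C)C)Cc1c(OC)cc(OCOC)c(C(=N)C[C@H](O[Li])c2cc(OC)c(OCOC)cc2OCOC)c1F | intermediate
24 | (2S)-7-methoxy-2-[5-methoxy-2,4-bis(methoxymethoxy)phenyl]-5-(methoxymethoxy)-8-[(2R)-5-methyl-2-(prop-1-en-2-yl)hex-4-en-1-yl]-2,3-dihydro-4H-chromen-4-imine | C=C(C)[C@H](CC=C(C)C)Cc1c(OC)cc(OCOC)c2c1O[C@H](c1cc(OC)c(OCOC)cc1OCOC)CC2=N | intermediate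
25 | (2S)-7-methoxy-2-[5-methoxy-2,4-bis(methoxymethoxy)phenyl]-5-(methoxymethoxy)-8-[(2R)-5-methyl-2-(prop-1-en-2-yl)hex-4-en-1-yl]-2,3-dihydro-4H-chromen-4-one | C=C(C)[C@H](CC=C(C)C)Cc1c(OC)cc(OCOC)c2c1O[C@H](c1cc(OC)c(OCOC)cc1OCOC)CC2=O | intermediate
26 | (2S)-2-(2,4-dihydroxy-5-methoxyphenyl)-5-hydroxy-7-methoxy-8-[(2R)-5-methyl-2-(prop-1-en-2-yl)hex-4-en-1-yl]-2,3-dihydro-4H-chromen-4-one | C=C(C)[C@H](CC=C(C)C)Cc1c(OC)cc(O)c2c1O[C@H](c1cc(OC)c(O)cc1O)CC2=O | target

Total step count: 13.
Longest linear sequence: 7 steps (steps 1, 2, 3, 4, 8, 12, 13).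

Steps most likely to fail

1. Step 12 (Proposed new method). The β-oxido alkyllithium may be lost through β-elimination or protonation before it has added to the electron-rich nitrile. The fluoride displacement may also stall at the weakly accepting N–H ketimine, leaving time for reversible ring-opening to erode C2. The fallback uses known reactions, separates the two bond formations and closes the ring from the ketone. It sets out from 21 and 16: 22 is generated as in step 12, 16 is added at −78 °C and the mixture is hydrolysed at once with cold dilute HCl, which should give the isolated β-hydroxy ketone (3S)-1-{2-fluoro-4-methoxy-6-(methoxymethoxy)-3-[(2R)-5-methyl-2-(prop-1-en-2-yl)hex-4-en-1-yl]phenyl}-3-hydroxy-3-[5-methoxy-2,4-bis(methoxymethoxy)phenyl]propan-1-one F1 (organolithium-to-nitrile ketone synthesis). F1 is then cyclised by ketone-activated intramolecular SNAr (K2CO3, DMF, 23 °C, short contact time to keep dehydration behind), which returns to the route at 25.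

2. Step 7. Deprotonation may occur at the other ring position (the hydrogen between OMe and the chelating OMOM group), or the aryllithium may lose LiF to an aryne on warming. The fallback reverses the order so that symmetry decides the metalation and sterics decide the hydroxylation. It sets out from 10: LiN(iPr)2 then I2 should give 2,6-difluoro-3-iodo-4-methoxybenzonitrile F2 (only one kind of ring hydrogen). Negishi coupling of F2 with 15 under the conditions of step 8 should give 2,6-difluoro-4-methoxy-3-[(2R)-5-methyl-2-(prop-1-en-2-yl)hex-4-en-1-yl]benzonitrile F3. KOH in DMSO–H2O should then replace the fluorine that is not flanked by the side chain, giving 2-fluoro-6-hydroxy-4-methoxy-3-[(2R)-5-methyl-2-(prop-1-en-2-yl)hex-4-en-1-yl]benzonitrile F4, and MOMCl/iPr2NEt converts F4 into 16, where the route is rejoined.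

3. Step 13. HCl or methanol may add to the isopropenyl and prenyl double bonds, or the side chain may undergo cation–olefin cyclisation. Acid may also open the C2–O1 bond, assisted by the dioxygenated aryl ring, with loss of configuration. The fallback is a non-protic silyl-transfer deprotection setting out from 25. Me3SiOSO2CF3 with 2,2'-bipyridyl (CH2Cl2, 0 °C) should exchange the three aryl MOM ethers for silyl ethers, giving (2S)-7-methoxy-2-[5-methoxy-2,4-bis(trimethylsilyloxy)phenyl]-8-[(2R)-5-methyl-2-(prop-1-en-2-yl)hex-4-en-1-yl]-5-(trimethylsilyloxy)-2,3-dihydro-4H-chromen-4-one F5. F5 is hydrolysed with water in THF at 23 °C to 26.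

Further compounds
F1 | step 12 | (3S)-1-{2-fluoro-4-methoxy-6-(methoxymethoxy)-3-[(2R)-5-methyl-2-(prop-1-en-2-yl)hex-4-en-1-yl]phenyl}-3-hydroxy-3-[5-methoxy-2,4-bis(methoxymethoxy)phenyl]propan-1-one | C=C(C)[C@H](CC=C(C)C)Cc1c(OC)cc(OCOC)c(C(=O)C[C@H](O)c2cc(OC)c(OCOC)cc2OCOC)c1F
F2 | step 7 | 2,6-difluoro-3-iodo-4-methoxybenzonitrile | N#Cc1c(F)cc(OC)c(I)c1F
F3 | step 7 | 2,6-difluoro-4-methoxy-3-[(2R)-5-methyl-2-(prop-1-en-2-yl)hex-4-en-1-yl]benzonitrile | C=C(C)[C@H](CC=C(C)C)Cc1c(OC)cc(F)c(C#N)c1F
F4 | step 7 | 2-fluoro-6-hydroxy-4-methoxy-3-[(2R)-5-methyl-2-(prop-1-en-2-yl)hex-4-en-1-yl]benzonitrile | C=C(C)[C@H](CC=C(C)C)Cc1c(OC)cc(O)c(C#N)c1F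
F5 | step 13 | (2S)-7-methoxy-2-[5-methoxy-2,4-bis(trimethylsilyloxy)phenyl]-8-[(2R)-5-methyl-2-(prop-1-en-2-yl)hex-4-en-1-yl]-5-(trimethylsilyloxy)-2,3-dihydro-4H-chromen-4-one | C=C(C)[C@H](CC=C(C)C)Cc1c(OC)cc(O[Si](C)(C)C)c2c1O[C@H](c1cc(OC)c(O[Si](C)(C)C)cc1O[Si](C)(C)C)CC2=O
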